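**Retrosynthetic overview**
- The pyranone (ring C) is the only ring formed and it is formed last. Its O1–C2 bond (C–O) is the strategic disconnection: the ring-A phenol oxygen adds to the ring-B carbonyl carbon of an acyclic 2-prenyl-1,3-diaryl-1,3-dione, and loss of water fixes the bond.
- C3–prenyl bond: C-prenylation of the central carbon of the dione, in the same flask and just before ring closure, with 2-methylbut-3-en-2-ol as the prenyl source (Pd π-prenyl).
- C2–C3 bond: crossed Claisen condensation of the trianion of 2',6'-dihydroxy-4'-methoxyacetophenone with MOM-protected methyl 2,4-dihydroxybenzoate.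
- Rings A and B are bought with all oxygens in place. The two ortho-OH groups of the ring-A ketone are equivalent, so ring closure can only give the 5-hydroxy-7-methoxy pattern.
- MOM ethers stop the ring-B 2'-OH from closing the other way and are removed by the acid of the last operation. Order: protect ring B → dione → prenylate / close ring C / deprotect.

Assumption: the target SMILES has no stereocentre and no stereogenic double bond, so it is achiral and needs no stereocontrol; the acetophenone used in step 2 and 2-methylbut-3-en-2-ol are taken as catalogue chemicals.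

**Step 1**
Reactants: 1 methyl 2,4-dihydroxybenzoate
Product: 2 methyl 2,4-bis(methoxymethoxy)benzoate
Conditions: NaH (2.5 equiv), MOMCl (2.6 equiv), DMF, 0 °C → rt
Reagents that add atoms: chloromethyl methyl ether (MOMCl), COCCl
Why: Williamson O-alkylation of both sodium phenoxides (NaH breaks the hydrogen bond of the 2-OH to the ester) gives acetal ethers that survive LiHMDS and Pd(0) and leave in the acid of step 3.

**Step 2**
Reactants: 2 methyl 2,4-bis(methoxymethoxy)benzoate; 3 1-(2,6-dihydroxy-4-methoxyphenyl)ethan-1-one (2',6'-dihydroxy-4'-methoxyacetophenone)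
Product: 4 1-[2,4-bis(methoxymethoxy)phenyl]-3-(2,6-dihydroxy-4-methoxyphenyl)propane-1,3-dione
Conditions: 3, LiHMDS (4.2 equiv), THF, −78 → −10 °C; then 2 (1.1 equiv), −78 °C → rt, 16 h; 1 M HCl to pH 4, 0 °C
Reagents that add atoms: none
Why: Crossed Claisen condensation (the polyanion variant of the Baker–Venkataraman dione synthesis) in which the ketone enolate carbon of the lithium trianion acylates on the non-enolisable methyl ester, driven by irreversible deprotonation of the 1,3-dione, while the phenoxides cannot be acylated permanently by a methyl ester.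

**Step 3**
Reactants: 4 1-[2,4-bis(methoxymethoxy)phenyl]-3-(2,6-dihydroxy-4-methoxyphenyl)propane-1,3-dione
Product: 7 2-(2,4-dihydroxyphenyl)-5-hydroxy-7-methoxy-3-(3-methylbut-2-en-1-yl)-4H-chromen-4-one, via 2-prenyl-1,3-dione 5 (not isolated), via bis-MOM flavone 6 (not isolated)
Conditions: Pd(PPh3)4 (5 mol%), PhCO2H (10 mol%), 2-methylbut-3-en-2-ol (1.3 equiv), THF–MeOH 4:1, 55 °C; strip volatiles; TsOH·H2O (0.2 equiv), THF, 50 °C; then MeOH, conc. HCl (to 2 M), 50 °C
Reagents that add atoms: 2-methylbut-3-en-2-ol, CC(C)(O)C=C
Why: Proposed new method: a one-flask "prenylative cyclodehydration" of a free-phenolic o-hydroxyaryl 1,3-dione, in which Pd(0)/PPh3 ionises the tertiary allylic alcohol (its OH activated by hydrogen bonding to PhCO2H and the acidic dione, water leaving) to the 1,1-dimethyl-π-allyl complex, the soft dione carbon attacks its unsubstituted terminus to give the linear prenyl group (small-bite PPh3 favours linear, and any phenol O-prenyl ether is re-ionised by Pd), the mono-prenylated dione 5 collapses to its ring-A cyclic hemiketal (this forms the O1–C2 bond and leaves no acidic C–H for a second allylation), TsOH expels water from the hemiketal through an oxocarbenium ion stabilised by the 2,4-dialkoxyphenyl group to lock the pyranone of 6 before the ring-B oxygens are unmasked, and 2 M HCl/MeOH then cleaves both MOM acetals; the closest known reactions are the Tsuji–Trost allylation of 1,3-diketones with allylic alcohols and the acid cyclodehydration of o-hydroxydibenzoylmethanes (Baker–Venkataraman flavone synthesis), which have not been merged or run on an unprotected 2,6-dihydroxyaryl dione; the labile stereocentre of 5 disappears on dehydration, so no stereocentre remains.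

**Compound list**
1 | methyl 2,4-dihydroxybenzoate | COC(=O)c1ccc(O)cc1O | starting material
2 | methyl 2,4-bis(methoxymethoxy)benzoate | COCOc1ccc(C(=O)OC)c(OCOC)c1 | intermediate
3 | 1-(2,6-dihydroxy-4-methoxyphenyl)ethan-1-one | COc1cc(O)c(C(C)=O)c(O)c1 | starting material
4 | 1-[2,4-bis(methoxymethoxy)phenyl]-3-(2,6-dihydroxy-4-methoxyphenyl)propane-1,3-dione (mixture of dione, enol and ring-A hemiketal tautomers) | COCOc1ccc(C(=O)CC(=O)c2c(O)cc(OC)cc2O)c(OCOC)c1 | intermediate
5 | 1-[2,4-bis(methoxymethoxy)phenyl]-3-(2,6-dihydroxy-4-methoxyphenyl)-2-(3-methylbut-2-en-1-yl)propane-1,3-dione (racemic and enolisable at C2; in equilibrium with its ring-A cyclic hemiketal) | COCOc1ccc(C(=O)C(CC=C(C)C)C(=O)c2c(O)cc(OC)cc2O)c(OCOC)c1 | intermediate (not isolated)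
6 | 2-[2,4-bis(methoxymethoxy)phenyl]-5-hydroxy-7-methoxy-3-(3-methylbut-2-en-1-yl)-4H-chromen-4-one | COCOc1ccc(-c2oc3cc(OC)cc(O)c3c(=O)c2CC=C(C)C)c(OCOC)c1 | intermediate (not isolated)
7 | 2-(2,4-dihydroxyphenyl)-5-hydroxy-7-methoxy-3-(3-methylbut-2-en-1-yl)-4H-chromen-4-one (achiral) | COc1cc(O)c2c(=O)c(CC=C(C)C)c(-c3ccc(O)cc3O)oc2c1 | target

**Totals**
Total step count: 3. Longest linear sequence: 3 steps (1 → 2 → 4 → 7); compound 3 enters in step 2.

**Steps most likely to fail**

1. Step 3 (the proposed new step). The alcohol may ionise slowly, prenylation may go to ring A, to a phenol oxygen or to the branched 1,1-dimethylallyl isomer, a MOM group may fall off before ring closure and let the ring-B 2'-OH close the other way, or acid may add to the prenyl alkene. The fallback uses known chemistry and puts the prenyl group on the ketone before the dione is made. It sets out from 3: LiHMDS (3.3 equiv), THF, −78 °C, then prenyl bromide (1.0 equiv, CC(C)=CCBr), −78 → 0 °C, alkylates the trianion at the enolate carbon to give 1-(2,6-dihydroxy-4-methoxyphenyl)-5-methylhex-4-en-1-one F1. Claisen condensation of F1 with 2 under the conditions of step 2 then gives the prenylated dione, and the fallback comes back to the route at 5, which is now isolated. From 5 the known single operation of acid cyclodehydration with MOM removal (2 M HCl, MeOH, 50 °C) leads through 6 to 7.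

2. Step 2. The lithium trianion of 3 may be poorly soluble and react sluggishly with the hindered, electron-rich ester. The fallback is the classical Baker–Venkataraman sequence through an aryl ester. It sets out from 2: LiOH, THF–MeOH–H2O, then acidification gives 2,4-bis(methoxymethoxy)benzoic acid F2. EDCI and DMAP in CH2Cl2 with 3 (1.0 equiv; its two OH groups are equivalent) give the mono-ester 2-acetyl-3-hydroxy-5-methoxyphenyl 2,4-bis(methoxymethoxy)benzoate F3. KOH in pyridine at 50 °C moves the aroyl group from oxygen to the enolate carbon, and the fallback comes back to the route at 4.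

3. Step 1. The hydrogen-bonded 2-OH of the salicylate may alkylate slowly and leave the 4-mono-MOM ester. The fallback avoids alkylating a salicylate and makes the ester carbon–carbon bond instead. It does not set out from a numbered compound: in place of 1 it starts from commercial 4-bromobenzene-1,3-diol F4. MOMCl with NaH in DMF gives 1-bromo-2,4-bis(methoxymethoxy)benzene F5. Bromine–lithium exchange with n-BuLi in THF at −78 °C gives [2,4-bis(methoxymethoxy)phenyl]lithium F6, which is added to excess methyl chloroformate at −78 °C, and the fallback comes back to the route at 2.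

**Further compounds**
F1 | step 3 | 1-(2,6-dihydroxy-4-methoxyphenyl)-5-methylhex-4-en-1-one | COc1cc(O)c(C(=O)CCC=C(C)C)c(O)c1
F2 | step 2 | 2,4-bis(methoxymethoxy)benzoic acid | COCOc1ccc(C(=O)O)c(OCOC)c1
F3 | step 2 | 2-acetyl-3-hydroxy-5-methoxyphenyl 2,4-bis(methoxymethoxy)benzoate | COCOc1ccc(C(=O)Oc2cc(OC)cc(O)c2C(C)=O)c(OCOC)c1
F4 | step 1 | 4-bromobenzene-1,3-diol | Oc1ccc(Br)c(O)c1
F5 | step 1 | 1-bromo-2,4-bis(methoxymethoxy)benzene | COCOc1ccc(Br)c(OCOC)c1
F6 | step 1 | [2,4-bis(methoxymethoxy)phenyl]lithium | [Li]c1ccc(OCOC)cc1OCOC
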